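(The data stem from a simulated flask on assumed constants.)

Take the constants first: I fit no rate constant to these runs, and I carry one number read from them.

in all of them: free catalyst 14 mM
- dusk: substrate 0.75 M; partner 0.75 M; temperature 70 °C; the very flask that is asked about, followed so far
- winter: substrate 0.50 M; partner 0.75 M; temperature 76 °C; run made earlier
- flask: substrate 0.75 M; partner 0.750 M; temperature 70 °C; time 30 h

- dusk (time / h: target / %, substrate / %): 1.33: 13.6, 86.8; 2.50: 15.7, 84.4; 4.00: 16.5, 83.4; 6.00: 16.4, 82.6; 10.0: 16.9, 83.4; 20.0: 16.9, 82.9
- winter (time / h: target / %, substrate / %): 0.833: 18.7, 80.8; 1.33: 19.7, 80.0; 2.50: 21.5, 78.6; 4.00: 22.4, 79.0; 6.00: 22.2, 79.3; 10.0: 21.6, 78.2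

(readings scatter by 0.5 percentage points)

- epsilon: at 30 h add partner, 50.0 % of the amount charged, then wait 15 h
- zeta: at 30 h raise the temperature by 10 K, then wait 15 h
- alpha: change nothing and wait 15 h more
- delta: at 30 h add free catalyst, 50.0 % of the amount charged, then wait 15 h

- additions leave the volume as it is
- a reading or a percentage of target counts all its forms, free or not

- target, in percent of the substrate first charged, at 30 h
- the option that brings most further target ("none" if no option brings more than 2 percentage points) (epsilon / zeta / alpha / delta / none)
- target present, in percent of the substrate first charged, after alpha
- target present, in percent of the substrate first charged, after delta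

In the dusk run, which is the flask itself, target reads 16.9 % at 20.0 h. It has barely moved since 4.00 h, so the flask stops long before 30 h. That reading is 0.127 M of target. The hotter winter run made 0.108 M. Substrate differs by a factor of 1.50, output by 1.18, and the temperature differs as well. I read a catalyst that stops working, not a balance. Partner, heat and waiting should then give nothing.

If substrate hardly matters to the rate, the round is pseudo-first-order in partner. A given catalyst charge at a given temperature then buys a fixed drop in the logarithm of partner. In the dusk run, partner charged over partner left gives a logarithm of 0.185. Call this the reach of a catalyst charge.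

Now spend it. By that reading the flask holds 0.623 M of partner. A fresh 50.0 % of catalyst, scaled in proportion, has a reach of 0.0925. That gains 7.3 percentage points, so my number is 24.2 %.

The weak link is that scaling. If catalyst dies by meeting catalyst, a thinner charge lives longer and its reach shrinks less than in proportion. A full reach would gain 14 points, which I take as the upper end of my estimate. Even the lower gain clears the threshold of 2 points, so I choose delta.

The forecast says 16.8 % now, 16.8 % after waiting and 23.2 % after delta, which is below my 24.2 %, and it names delta. Its ground: “The catalyst is therefore dead by 30 h, so partner, heat or waiting give nothing.”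

The flask gives 16.8 %, then 16.8 % after alpha and 27.5 % after delta, a gain of 11 points.

    substrate + partner + free catalyst → target + free catalyst, rate k1*[substrate]*[partner]*[free catalyst]/(1 + ([substrate]/sat1)) (10.6 mM, k = 65.3 /M²/min, Ea = 49.0 kJ/mol)
    crystals ⇌ target, rate k2*(cs2 - [target]) while solid is left; crystals form when [target] > cs2 (solubility = 0.500 M, k = 0.222 /min)
    free catalyst → spent catalyst A (k = 0.0122 /min, Ea = 119 kJ/mol)
    2 free catalyst → spent catalyst B (k = 4.49 /M/min, Ea = 44.0 kJ/mol)
    (constants at 70 °C)

The forecast stands within its margins. At 30.0 h the flask holds 0 % of its catalyst charge as free catalyst, 23.5 % as spent catalyst A and 76.5 % as spent catalyst B, which forms from pairs. The fresh charge of delta reached 0.138 in the flask, more than its proportional share. Now carry the full reach to the neighbour charged with 0.30 M of substrate and otherwise like the flask. The same partner drop predicts 42.3 % of target. That neighbour gives 40.9 %, with 84 % of its partner left.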